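West keeps 25.2 % of its substrate at 12.0 h, more than east's 0 %. West's activator leaves 26.3 % of the substrate uncovered, so the two go about one to one. Carry one number, read in west at that time: 0.632, the late share, ring per part of substrate consumed.

in all of them: substrate 0.19 M

| flask | activator | remark | time |
|---|---|---|---|
| west | 0.14 M | run made earlier |  |
| east | 0.38 M | run made earlier |  |
| autumn | 0.210 M |  | 12 h |
| noon | 0.520 M |  | 12 h |

| run | time / h | ring / % | substrate / % |
|---|---|---|---|
| west | 1.50 | 27.6 | 55.3 |
| west | 3.00 | 42.2 | 41.2 |
| west | 5.00 | 46.6 | 31.6 |
| west | 6.00 | 46.8 | 30.9 |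
| west | 8.00 | 47.2 | 27.2 |
| west | 10.0 | 47.1 | 25.3 |
| west | 12.0 | 47.3 | 25.2 |
| east | 0.667 | 24.8 | 40.4 |
| east | 2.00 | 65.6 | 10.5 |
| east | 3.00 | 72.5 | 4.5 |
| east | 5.00 | 72.1 | 0 |
| east | 8.00 | 66.4 | 0.7 |
| east | 10.0 | 64.9 | 0 |
| east | 12.0 | 64.1 | 0 |

(each reading ± 0.5 percentage points)

1. which of the two there is more of at the end, autumn (ring / isomer of the product)
2. which of the two there is more of at the end, noon (ring / isomer of the product)
3. final ring, as a percentage of the substrate charged, in autumn
4. final ring, as a percentage of the substrate charged, in noon



Climb the ladder from the fastest rung. East at 2.00 h gives a second-order constant of 4.37 M⁻¹ h⁻¹. With that, noon's substrate, pseudo-first-order at the start with activator as charged, has a reckoned half-life of 0.305 h.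

Next comes ring. In east it reads 72.5 % at 3.00 h, then falls to 64.1 %. Taken against the share, that overshoot reads as a decay at 0.332 h⁻¹, a half-time of 2.08 h, slower than noon's substrate, so noon first fills with fresh ring, then relaxes.

Last comes autumn's tail. Autumn's activator as charged exceeds its substrate by 0.105 of the substrate charge, which gives a time of 11.4 h, longer than the relaxation, so autumn still holds substrate late, while its ring relaxes as it forms.

Now reckon ring as share times consumed, and compute only the correction. You reckon that autumn keeps 4.89 % of its substrate, so its ring comes to 60.1 %. For noon, take the charge as consumed, as east's substrate reads 0 % at 12.0 h, and add east's remaining overshoot of 0.86 percentage points, so you reckon ring at 64.1 %. The share leaves 0.368 of each part consumed for the other products, less than it gives ring, so you reckon ring ahead of the isomer of the product in autumn and noon.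

The forecast says ring and ring, with 60.5 % for autumn, above your figure, and 63.5 % for noon, below it, on the view “kinetic ring equilibrating with its isomer at about 63:37”.

Autumn ends with ring at 60.8 % against 27.8 % of the isomer of the product, and noon with 64.2 % against 31.2 %.

    substrate + activator → activated form (k = 4.20 M⁻¹ h⁻¹)
    activated form → ring (k = 1.60 h⁻¹)
    substrate + activated form → open dimer (k = 0.840 M⁻¹ h⁻¹)
    ring ⇌ isomer of the product (K = 0.510, k = 0.110 h⁻¹)

Autumn's ring per substrate consumed comes to 0.633 at 12.0 h. With substrate as charged, activated form has a half-life of 4.3 h by its loss with substrate to open dimer, longer than the 0.433 h of its step to ring. On a further flask, like autumn but charged with 0.048 M of substrate, 0.021 % of it remains, so the share gives 63.2 %, yet that flask holds 66.6 % of ring, with open dimer at 1.66 % against autumn's 6.94 %.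

Readings and results come from a simulation for substances that don't exist, noise included.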